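The synthesis rests on one disconnection: the C3–C4 bond of the 3-methyltetronic acid ring (O1, C2, C3, C4, C5). Cutting it leaves a propanoate ester (C2, C3) on the enol oxygen O1 of an α-oxygenated acrylate C4–C5=C6, so the exocyclic C5=C6 geometry (C7 cis to C4) can be fixed by olefination while the chain is still open. A single Dieckmann condensation then makes C3–C4, closes the only new ring and carries that geometry into the E-ylidene lactone. Its substrate is the methyl (2E)-2-(propanoyloxy)enoate 25 of the full chain, C7 already S and the furyl ketone masked as a dioxolane.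

Key step: step 14

Remark: locants O1 and C2–C18 follow the tetronic acid ring and continue along the side chain to the ketone carbon C18; methyl glyoxylate 19 is assumed to be used as the monomer, freshly distilled from P2O5.

Step 1
Reactants: 1 (R)-3-bromo-2-methylpropan-1-ol
Product: 2 [(2R)-3-bromo-2-methylpropoxy](tert-butyl)dimethylsilane
Conditions: TBSCl, imidazole, CH2Cl2, 0 °C → rt
Reagents that add atoms: tert-butyldimethylsilyl chloride, CC(C)(C)[Si](C)(C)Cl
Why: Standard silylation of a primary alcohol with a silyl chloride and imidazole; the stereocentre is not touched.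

Step 2
Reactants: 2 [(2R)-3-bromo-2-methylpropoxy](tert-butyl)dimethylsilane; 3 (4-bromobut-1-yn-1-yl)trimethylsilane
Product: 5 tert-butyldimethyl{[(2S)-2-methyl-7-(trimethylsilyl)hept-6-yn-1-yl]oxy}silane, via Grignard reagent 4 (not isolated)
Conditions: 3, Mg, THF, rt → 40 °C; then 2, Li2CuCl4 (3 mol %), THF, −10 °C → rt
Reagents that add atoms: none
Why: Kochi-type copper-catalysed sp3–sp3 cross-coupling of a primary alkyl bromide with a primary Grignard reagent forms C8–C9; the stereocentre lies next to, not at, the reacting carbon, and its descriptor changes from R to S only because the CIP priorities change.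

Step 3
Reactants: 5 tert-butyldimethyl{[(2S)-2-methyl-7-(trimethylsilyl)hept-6-yn-1-yl]oxy}silane
Product: 6 tert-butyldimethyl{[(2S)-2-methylhept-6-yn-1-yl]oxy}silane
Conditions: K2CO3, MeOH, rt
Reagents that add atoms: none
Why: Base-catalysed methanolysis of the alkynyl C–Si bond (protiodesilylation) frees the terminal alkyne and leaves the silyl ether intact.

Step 4
Reactants: 7 2-methyl-2-vinyloxirane
Product: 8 (2E)-4-chloro-2-methylbut-2-en-1-ol
Conditions: TiCl4, CH2Cl2, −85 °C; aq. HCl
Reagents that add atoms: titanium tetrachloride, Cl[Ti](Cl)(Cl)Cl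
Why: Lewis-acid-promoted SN2′ opening of a vinyl epoxide, with chloride adding to the vinyl terminus as the C–O bond breaks, is an established entry to this chloro alcohol and sets the C14=C15 geometry as E (CH2Cl trans to CH2O).

Step 5
Reactants: 6 tert-butyldimethyl{[(2S)-2-methylhept-6-yn-1-yl]oxy}silane; 8 (2E)-4-chloro-2-methylbut-2-en-1-ol
Product: 11 (2E,5E,10S)-11-[(tert-butyldimethylsilyl)oxy]-2,6,10-trimethylundeca-2,5-dien-1-ol, via alkenylalane 9 (not isolated), via aluminium alkoxide 10 (not isolated)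
Conditions: 6, AlMe3 (3 equiv), Cp2ZrCl2 (0.3 equiv), CH2Cl2, 0 °C → rt; then 10 [from 8 (1.3 equiv) and AlMe3, THF, 0 °C], Pd(PPh3)4 (5 mol %), THF, rt; cold 1 M HCl
Reagents that add atoms: trimethylaluminium, C[Al](C)C
Why: Negishi zirconium-catalysed carboalumination adds CH3 and aluminium syn across the terminal alkyne (CH3 to C11, metal to C12, hence 11E), and the subsequent alkenyl–allyl cross-coupling catalysed by zerovalent palladium joins C12 to the unhindered allyl terminus C13 with retention of both alkene geometries, the chloride ionising much faster than the aluminium alkoxide.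

Step 6
Reactants: 11 (2E,5E,10S)-11-[(tert-butyldimethylsilyl)oxy]-2,6,10-trimethylundeca-2,5-dien-1-ol
Product: 12 {[(2S,6E,9E)-11-bromo-2,6,10-trimethylundeca-6,9-dien-1-yl]oxy}(tert-butyl)dimethylsilane
Conditions: CBr4, PPh3, CH2Cl2, −20 → 0 °C
Reagents that add atoms: carbon tetrabromide, BrC(Br)(Br)Br
Why: The Appel reaction converts the primary allylic alcohol into the bromide by SN2 displacement of an oxyphosphonium group under neutral conditions that spare the silyl ether and the skipped diene.

Step 7
Reactants: 12 {[(2S,6E,9E)-11-bromo-2,6,10-trimethylundeca-6,9-dien-1-yl]oxy}(tert-butyl)dimethylsilane; 13 3-acetylfuran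
Product: 15 (4E,7E,12S)-13-[(tert-butyldimethylsilyl)oxy]-1-(furan-3-yl)-4,8,12-trimethyltrideca-4,7-dien-1-one, via lithium enolate 14 (not isolated)
Conditions: 13 (2 equiv), LiN(i-Pr)2, THF, −78 °C; then 12, DMPU, −78 → −20 °C
Reagents that add atoms: none
Why: SN2 alkylation of the kinetic lithium enolate of a methyl ketone by a reactive primary allylic bromide forms C16–C17, and the excess of enolate keeps the bromide limiting so that double alkylation is suppressed.

Step 8
Reactants: 15 (4E,7E,12S)-13-[(tert-butyldimethylsilyl)oxy]-1-(furan-3-yl)-4,8,12-trimethyltrideca-4,7-dien-1-one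
Product: 16 tert-butyl{[(2S,6E,9E)-12-[2-(furan-3-yl)-1,3-dioxolan-2-yl]-2,6,10-trimethyldodeca-6,9-dien-1-yl]oxy}dimethylsilane
Conditions: Me3SiOCH2CH2OSiMe3, Me3SiOTf (10 mol %), CH2Cl2, −78 → 0 °C; pyridine quench
Reagents that add atoms: 1,2-bis(trimethylsilyloxy)ethane, C[Si](C)(C)OCCO[Si](C)(C)C
Why: Noyori ketalisation (silyl triflate catalysis with the bis-silylated diol) masks the ketone without a protic acid, so the silyl ether, the furan and the alkenes should not be affected.

Step 9
Reactants: 16 tert-butyl{[(2S,6E,9E)-12-[2-(furan-3-yl)-1,3-dioxolan-2-yl]-2,6,10-trimethyldodeca-6,9-dien-1-yl]oxy}dimethylsilane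
Product: 17 (2S,6E,9E)-12-[2-(furan-3-yl)-1,3-dioxolan-2-yl]-2,6,10-trimethyldodeca-6,9-dien-1-ol
Conditions: Bu4NF, THF, 0 °C → rt
Reagents that add atoms: none
Why: Fluoride-induced cleavage of the Si–O bond frees the primary alcohol, and the dioxolane is stable to these basic conditions.

Step 10
Reactants: 17 (2S,6E,9E)-12-[2-(furan-3-yl)-1,3-dioxolan-2-yl]-2,6,10-trimethyldodeca-6,9-dien-1-ol
Product: 18 (2S,6E,9E)-12-[2-(furan-3-yl)-1,3-dioxolan-2-yl]-2,6,10-trimethyldodeca-6,9-dienal
Conditions: Dess–Martin periodinane, NaHCO3, CH2Cl2, 0 °C → rt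
Reagents that add atoms: none
Why: Dess–Martin oxidation under bicarbonate buffer stops at the aldehyde and, being fast and non-basic, should not epimerise the α-stereocentre C7 or open the dioxolane.

Step 11
Reactants: 19 methyl glyoxylate; 20 bis(2,2,2-trifluoroethyl) phosphite
Product: 21 methyl 2-[bis(2,2,2-trifluoroethoxy)phosphoryl]-2-hydroxyacetate
Conditions: PhMe, 60 °C, no base
Reagents that add atoms: none
Why: Pudovik hydrophosphonylation, addition of the P–H bond across the strongly electrophilic aldehyde carbonyl; the absence of base avoids phospha-Brook rearrangement of the adduct.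

Step 12
Reactants: 21 methyl 2-[bis(2,2,2-trifluoroethoxy)phosphoryl]-2-hydroxyacetate; 22 propanoyl chloride
Product: 23 methyl 2-[bis(2,2,2-trifluoroethoxy)phosphoryl]-2-(propanoyloxy)acetate
Conditions: pyridine, CH2Cl2, 0 °C
Reagents that add atoms: none
Why: O-acylation of the secondary alcohol by an acid chloride, with pyridine as a base too weak to deprotonate the phosphonate.

Step 13
Reactants: 18 (2S,6E,9E)-12-[2-(furan-3-yl)-1,3-dioxolan-2-yl]-2,6,10-trimethyldodeca-6,9-dienal; 23 methyl 2-[bis(2,2,2-trifluoroethoxy)phosphoryl]-2-(propanoyloxy)acetate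
Product: 25 methyl (2E,4S,8E,11E)-14-[2-(furan-3-yl)-1,3-dioxolan-2-yl]-4,8,12-trimethyl-2-(propanoyloxy)tetradeca-2,8,11-trienoate, via potassium phosphonate salt 24 (not isolated)
Conditions: 23, KN(SiMe3)2, 18-crown-6, THF, −78 °C; then 18, −78 °C
Reagents that add atoms: none
Why: Horner–Wadsworth–Emmons olefination in its Still–Gennari form: with the electron-poor bis(trifluoroethyl) phosphonate and a dissociated potassium counter-ion, addition is irreversible and elimination fast, so the kinetic adduct, which places the aldehyde residue cis to the ester as with other α-heteroatom-substituted reagents of this class, should give the 2E enol ester (C7 cis to C4), and C7 should not epimerise because the aldehyde meets only the preformed, weakly basic carbanion at −78 °C.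

Step 14
Reactants: 25 methyl (2E,4S,8E,11E)-14-[2-(furan-3-yl)-1,3-dioxolan-2-yl]-4,8,12-trimethyl-2-(propanoyloxy)tetradeca-2,8,11-trienoate
Product: 27 (5E)-5-{(2S,6E,9E)-12-[2-(furan-3-yl)-1,3-dioxolan-2-yl]-2,6,10-trimethyldodeca-6,9-dien-1-ylidene}-4-hydroxy-3-methylfuran-2(5H)-one, via lithium tetronate 26 (not isolated)
Conditions: LiN(SiMe3)2 (2.5 equiv), THF, −78 °C (25 added slowly to the base) → −20 °C; cold 0.5 M HCl to pH 3; light excluded
Reagents that add atoms: none
Why: The amide base removes an α-hydrogen of the propanoyl group (C3) and the lithium enolate adds to the neighbouring methyl ester carbonyl C4; loss of methoxide from the tetrahedral intermediate forms C3–C4 and the β-keto lactone, which a second equivalent of base converts at once into the tetronate 26, so the condensation cannot revert. This is a Dieckmann (intramolecular Claisen) condensation of the kind used to close tetronic acids and pulvinones from α-acyloxy esters and enol esters. The single new ring, the lactone O1–C2–C3–C4–C5, closes in a 5-exo-trig mode, the alternative attack of C3 on C6 being a disfavoured 5-endo-trig process. No stereocentre is created: the C5=C6 bond takes no part, so the cis relation of C7 and C4 set in step 13 should pass into the ring as the E-ylidene and C7 should stay S. The selectivity required is site selectivity of deprotonation, the propanoyl CH2 in preference to the γ-hydrogen at C7 and to any hydrogen next to the ketone; it is secured by allylic 1,3-strain, which holds the tertiary C7–H in the alkene plane and out of overlap with the acrylate π system, by the bulky base at low temperature, and by the dioxolane, which removes the more acidic ketone α-hydrogens. Adding 25 to an excess of base keeps unreacted enol ester from accumulating beside the liberated methoxide.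

Step 15
Reactants: 27 (5E)-5-{(2S,6E,9E)-12-[2-(furan-3-yl)-1,3-dioxolan-2-yl]-2,6,10-trimethyldodeca-6,9-dien-1-ylidene}-4-hydroxy-3-methylfuran-2(5H)-one
Product: 28 (5E)-5-[(2S,6E,9E)-13-(furan-3-yl)-2,6,10-trimethyl-13-oxotrideca-6,9-dien-1-ylidene]-4-hydroxy-3-methylfuran-2(5H)-one
Conditions: 1 M aq. HCl, THF, rt, light excluded
Reagents that add atoms: water, O
Why: Acid-catalysed ketal hydrolysis, made easy by the 3-furyl group that stabilises the oxocarbenium ion, releases the ketone, while the tetronic acid, the E-ylidene bond and the skipped diene should be stable to dilute aqueous acid in the dark.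

Compound list
1 | (R)-3-bromo-2-methylpropan-1-ol | OC[C@@H](C)CBr | starting material
2 | [(2R)-3-bromo-2-methylpropoxy](tert-butyl)dimethylsilane | CC(C)(C)[Si](C)(C)OC[C@@H](C)CBr | intermediate
3 | (4-bromobut-1-yn-1-yl)trimethylsilane | C[Si](C)(C)C#CCCBr | starting material
4 | [4-(trimethylsilyl)but-3-yn-1-yl]magnesium bromide (not isolated) | C[Si](C)(C)C#CCC[Mg]Br | intermediate
5 | tert-butyldimethyl{[(2S)-2-methyl-7-(trimethylsilyl)hept-6-yn-1-yl]oxy}silane | CC(C)(C)[Si](C)(C)OC[C@@H](C)CCCC#C[Si](C)(C)C | intermediate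
6 | tert-butyldimethyl{[(2S)-2-methylhept-6-yn-1-yl]oxy}silane | CC(C)(C)[Si](C)(C)OC[C@@H](C)CCCC#C | intermediate
7 | 2-methyl-2-vinyloxirane (isoprene monoxide, racemic) | CC1(CO1)C=C | starting material
8 | (2E)-4-chloro-2-methylbut-2-en-1-ol | OC/C(C)=C/CCl | intermediate
9 | {(1E,6S)-7-[(tert-butyldimethylsilyl)oxy]-2,6-dimethylhept-1-en-1-yl}dimethylalane (not isolated) | CC(C)(C)[Si](C)(C)OC[C@@H](C)CCC/C(C)=C/[Al](C)C | intermediate
10 | {[(2E)-4-chloro-2-methylbut-2-en-1-yl]oxy}dimethylalane (not isolated) | C[Al](C)OC/C(C)=C/CCl | intermediate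
11 | (2E,5E,10S)-11-[(tert-butyldimethylsilyl)oxy]-2,6,10-trimethylundeca-2,5-dien-1-ol | CC(C)(C)[Si](C)(C)OC[C@@H](C)CCC/C(C)=C/C/C=C(\C)CO | intermediate
12 | {[(2S,6E,9E)-11-bromo-2,6,10-trimethylundeca-6,9-dien-1-yl]oxy}(tert-butyl)dimethylsilane | CC(C)(C)[Si](C)(C)OC[C@@H](C)CCC/C(C)=C/C/C=C(\C)CBr | intermediate
13 | 3-acetylfuran (1-(furan-3-yl)ethan-1-one) | CC(=O)c1ccoc1 | starting material
14 | lithium 1-(furan-3-yl)ethen-1-olate (not isolated) | [Li]OC(=C)c1ccoc1 | intermediate
15 | (4E,7E,12S)-13-[(tert-butyldimethylsilyl)oxy]-1-(furan-3-yl)-4,8,12-trimethyltrideca-4,7-dien-1-one | CC(C)(C)[Si](C)(C)OC[C@@H](C)CCC/C(C)=C/C/C=C(\C)CCC(=O)c1ccoc1 | intermediate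
16 | tert-butyl{[(2S,6E,9E)-12-[2-(furan-3-yl)-1,3-dioxolan-2-yl]-2,6,10-trimethyldodeca-6,9-dien-1-yl]oxy}dimethylsilane | CC(C)(C)[Si](C)(C)OC[C@@H](C)CCC/C(C)=C/C/C=C(\C)CCC1(OCCO1)c2ccoc2 | intermediate
17 | (2S,6E,9E)-12-[2-(furan-3-yl)-1,3-dioxolan-2-yl]-2,6,10-trimethyldodeca-6,9-dien-1-ol | OC[C@@H](C)CCC/C(C)=C/C/C=C(\C)CCC1(OCCO1)c2ccoc2 | intermediate
18 | (2S,6E,9E)-12-[2-(furan-3-yl)-1,3-dioxolan-2-yl]-2,6,10-trimethyldodeca-6,9-dienal | O=C[C@@H](C)CCC/C(C)=C/C/C=C(\C)CCC1(OCCO1)c2ccoc2 | intermediate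
19 | methyl glyoxylate (methyl 2-oxoacetate) | COC(=O)C=O | starting material
20 | bis(2,2,2-trifluoroethyl) phosphite | O=[PH](OCC(F)(F)F)OCC(F)(F)F | starting material
21 | methyl 2-[bis(2,2,2-trifluoroethoxy)phosphoryl]-2-hydroxyacetate (racemic) | COC(=O)C(O)P(=O)(OCC(F)(F)F)OCC(F)(F)F | intermediate
22 | propanoyl chloride | CCC(=O)Cl | starting material
23 | methyl 2-[bis(2,2,2-trifluoroethoxy)phosphoryl]-2-(propanoyloxy)acetate (racemic) | CCC(=O)OC(C(=O)OC)P(=O)(OCC(F)(F)F)OCC(F)(F)F | intermediate
24 | potassium salt of the carbanion of 23 (not isolated) | CCC(=O)O[C-](C(=O)OC)P(=O)(OCC(F)(F)F)OCC(F)(F)F.[K+] | intermediate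
25 | methyl (2E,4S,8E,11E)-14-[2-(furan-3-yl)-1,3-dioxolan-2-yl]-4,8,12-trimethyl-2-(propanoyloxy)tetradeca-2,8,11-trienoate | COC(=O)/C(=C\[C@@H](C)CCC/C(C)=C/C/C=C(\C)CCC1(OCCO1)c2ccoc2)OC(=O)CC | intermediate
26 | lithium salt (tetronate) of 27 (not isolated) | CC1=C([O-])/C(=C\[C@@H](C)CCC/C(C)=C/C/C=C(\C)CCC2(OCCO2)c3ccoc3)OC1=O.[Li+] | intermediate
27 | (5E)-5-{(2S,6E,9E)-12-[2-(furan-3-yl)-1,3-dioxolan-2-yl]-2,6,10-trimethyldodeca-6,9-dien-1-ylidene}-4-hydroxy-3-methylfuran-2(5H)-one | CC1=C(O)/C(=C\[C@@H](C)CCC/C(C)=C/C/C=C(\C)CCC2(OCCO2)c3ccoc3)OC1=O | intermediate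
28 | (5E)-5-[(2S,6E,9E)-13-(furan-3-yl)-2,6,10-trimethyl-13-oxotrideca-6,9-dien-1-ylidene]-4-hydroxy-3-methylfuran-2(5H)-one (CNP0018619.1) | CC1=C(O)/C(=C\[C@@H](C)CCC/C(C)=C/C/C=C(\C)CCC(=O)c2ccoc2)OC1=O | target

Total step count: 15.
Longest linear sequence: 12 steps (steps 1, 2, 3, 5, 6, 7, 8, 9, 10, 13, 14 and 15, counted from bromo alcohol 1).

Steps most likely to fail

Step 14. The propanoate enolate may fragment by loss of methylketene before it closes the ring, the base may cleave the enol ester, or deprotonation at C7 may scramble the alkene geometry and the stereocentre. The fallback builds the ring first and the alkene second, and sets out from aldehyde 18. 4-Methoxy-3-methylfuran-2(5H)-one F1, made from commercial 3-methyltetronic acid with Me2SO4 and K2CO3, is lithiated at C5 with LiN(i-Pr)2 at −78 °C and added to 18 to give the aldol adduct F2. Mesylation (MsCl, Et3N) to the mesylate F3 and elimination with DBU should give the 5-ylidene tetronate, expected mainly as the Z-ylidene methyl ether F4. Irradiation (hν, 350 nm) equilibrates it with the E-ylidene methyl ether F5, which is separated by chromatography while F4 is recycled. Demethylation of F5 with n-PrSLi in HMPA at rt comes back to the route at 27.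

Step 13. The cis selectivity of the olefination may be lost, so that C7 ends up trans to the ester. The fallback corrects the geometry after ring closure, and sets out from 18 and 23. The Z-enol ester F6 formed in the olefination is not discarded but cyclised under the conditions of step 14 to the Z-ylidene tetronic acid F7. Irradiation of F7 (hν, 350 nm, MeCN) establishes the E/Z photostationary mixture of the ylidene lactone, a known behaviour of 5-ylidene tetronic acids; 27 is separated by chromatography and F7 is irradiated again. The route is rejoined at 27.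

Step 5. The alkenylalane may be protonated by incompletely metalated 8, the aluminium alkoxide may ionise in competition with the chloride, the allyl unit may transpose, and methylalumination may give some of the regioisomer. The fallback replaces aluminium by tin in the coupling, and sets out from alkyne 6. The alkenylalane 9 is quenched with I2 to give the alkenyl iodide F8, which is purified. Iodine–lithium exchange (t-BuLi, Et2O, −78 °C) and Bu3SnCl give the alkenylstannane F9. A Stille coupling of F9 with the free chloro alcohol 8 (Pd(PPh3)4, THF, 50 °C), which tolerates the hydroxyl group and retains alkene geometry, comes back to the route at 11.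

Further compounds
F1 | step 14 | 4-methoxy-3-methylfuran-2(5H)-one | COC1=C(C)C(=O)OC1
F2 | step 14 | 5-{(2S,6E,9E)-12-[2-(furan-3-yl)-1,3-dioxolan-2-yl]-1-hydroxy-2,6,10-trimethyldodeca-6,9-dien-1-yl}-4-methoxy-3-methylfuran-2(5H)-one (mixture of diastereomers at ring C5 and the carbinol carbon) | COC1=C(C)C(=O)OC1C(O)[C@@H](C)CCC/C(C)=C/C/C=C(\C)CCC2(OCCO2)c3ccoc3
F3 | step 14 | methanesulfonate of F2 | COC1=C(C)C(=O)OC1C(OS(C)(=O)=O)[C@@H](C)CCC/C(C)=C/C/C=C(\C)CCC2(OCCO2)c3ccoc3
F4 | step 14 | (5Z)-5-{(2S,6E,9E)-12-[2-(furan-3-yl)-1,3-dioxolan-2-yl]-2,6,10-trimethyldodeca-6,9-dien-1-ylidene}-4-methoxy-3-methylfuran-2(5H)-one | CC1=C(OC)/C(=C/[C@@H](C)CCC/C(C)=C/C/C=C(\C)CCC2(OCCO2)c3ccoc3)OC1=O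
F5 | step 14 | (5E)-5-{(2S,6E,9E)-12-[2-(furan-3-yl)-1,3-dioxolan-2-yl]-2,6,10-trimethyldodeca-6,9-dien-1-ylidene}-4-methoxy-3-methylfuran-2(5H)-one | CC1=C(OC)/C(=C\[C@@H](C)CCC/C(C)=C/C/C=C(\C)CCC2(OCCO2)c3ccoc3)OC1=O
F6 | step 13 | methyl (2Z,4S,8E,11E)-14-[2-(furan-3-yl)-1,3-dioxolan-2-yl]-4,8,12-trimethyl-2-(propanoyloxy)tetradeca-2,8,11-trienoate | COC(=O)/C(=C/[C@@H](C)CCC/C(C)=C/C/C=C(\C)CCC1(OCCO1)c2ccoc2)OC(=O)CC
F7 | step 13 | (5Z)-5-{(2S,6E,9E)-12-[2-(furan-3-yl)-1,3-dioxolan-2-yl]-2,6,10-trimethyldodeca-6,9-dien-1-ylidene}-4-hydroxy-3-methylfuran-2(5H)-one | CC1=C(O)/C(=C/[C@@H](C)CCC/C(C)=C/C/C=C(\C)CCC2(OCCO2)c3ccoc3)OC1=O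
F8 | step 5 | tert-butyl{[(2S,6E)-7-iodo-2,6-dimethylhept-6-en-1-yl]oxy}dimethylsilane | CC(C)(C)[Si](C)(C)OC[C@@H](C)CCC/C(C)=C/I
F9 | step 5 | tert-butyldimethyl{[(2S,6E)-2,6-dimethyl-7-(tributylstannyl)hept-6-en-1-yl]oxy}silane | CC(C)(C)[Si](C)(C)OC[C@@H](C)CCC/C(C)=C/[Sn](CCCC)(CCCC)CCCC
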